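**Plan**
1. Locants (carotenoid numbering): ring A is the cyclohexene C1–C6 (OH at C3), C7 its CH2, C8 the ketone carbon, C9 carries CH2OH (C19); ring B is the cyclohex-2-enyl ring C1'–C6' at the far end.
2. Cuts: C7–C8 first (C10 ring A allyl unit + C30 polyenal), then C11=C12 and C11'=C12' (two Horner–Wadsworth–Emmons reactions on a C10 dialdehyde), C9=C10 (cross-metathesis) and C9'=C10' (olefination of α-ionone).
3. Enabling feature: C7 is the unsubstituted end of the allyl unit C7–C6=C5 of ring A, whose other end C5 is fully substituted, and C8 is a carbonyl carbon. An allylbarium at C7 therefore attacks a C8 aldehyde through C7; C8 is carried as the alcohol and raised to the ketone afterwards.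
4. Forward: the ring B side chain grows C13 → C15 → C25 → C30; the ring A allyl chloride is made separately; both are joined at C7–C8, then oxidation and desilylation.
5. Stereochemistry: C6' from (R)-α-ionone; C3' by catalyst- and substrate-controlled ketone reduction trans to the side chain; C3 from (4R,6R)-actinol; E alkenes from phosphonate olefinations; C9=C10 geometry from the metathesis.

Key step: step 18

Assumption: (R)-α-ionone, (4R,6R)-actinol and the C10 dialdehyde are taken as purchasable single compounds; TBS = tert-butyldimethylsilyl; 27 is carried as both C8 epimers because C8 becomes a carbonyl carbon.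

**Step 1**
Reactants: 1 (R)-α-ionone; 2 triethyl phosphonoacetate
Product: 3 ethyl (2E,4E)-3-methyl-5-[(1R)-2,6,6-trimethylcyclohex-2-en-1-yl]penta-2,4-dienoate
Conditions: NaH, THF, 0 °C to 50 °C; minor 2Z isomer removed by chromatography
Reagents that add atoms: none
Why: Horner–Wadsworth–Emmons olefination of the methyl ketone should give mainly the 2E dienoate (C9'=C10'), and the weakly basic stabilised anion should not deprotonate C6', so the stereocentre of 1 is kept.

**Step 2**
Reactants: 3 ethyl dienoate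
Product: 4 ethyl (2E,4E)-3-methyl-5-[(1R)-2,6,6-trimethyl-4-oxocyclohex-2-en-1-yl]penta-2,4-dienoate
Conditions: t-BuOOH, CrO3 (cat.), CH2Cl2, rt
Reagents that add atoms: tert-butyl hydroperoxide, CC(C)(C)OO
Why: Chromium-catalysed radical allylic oxidation at the only ring methylene next to C4'=C5' (C3') is the reaction type known for α-ionone and its homologues, and the neutral medium should keep C6' (γ to the new enone) from epimerising.

**Step 3**
Reactants: 4 ring enone
Product: 5 ethyl (2E,4E)-5-[(1R,4R)-4-hydroxy-2,6,6-trimethylcyclohex-2-en-1-yl]-3-methylpenta-2,4-dienoate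
Conditions: (S)-2-methyl-CBS-oxazaborolidine (20 mol %), catecholborane, toluene, −78 °C
Reagents that add atoms: none
Why: Corey–Bakshi–Shibata reduction with the alkenyl side as the large group should set C3' as R, and the axial C1' methyl group on the face opposite the side chain blocks the other approach, so catalyst and substrate should agree on the trans alcohol while the dienoate is untouched.

**Step 4**
Reactants: 5 allylic alcohol
Product: 6 TBS ether of 5
Conditions: TBSCl, imidazole, DMF, rt
Reagents that add atoms: tert-butyldimethylsilyl chloride, CC(C)(C)[Si](C)(C)Cl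
Why: Standard silylation of a secondary alcohol protects the acid-sensitive allylic C3' oxygen for the organometallic and basic steps ahead.

**Step 5**
Reactants: 6 silylated ester
Product: 7 (2E,4E)-5-[(1R,4R)-4-(TBS-oxy)-2,6,6-trimethylcyclohex-2-en-1-yl]-3-methylpenta-2,4-dien-1-ol
Conditions: i-Bu2AlH, CH2Cl2, −78 °C; Rochelle salt work-up
Reagents that add atoms: none
Why: Hydride reduction of a conjugated ester with i-Bu2AlH should stop cleanly at the allylic alcohol (1,2-reduction) and leaves the silyl ether and the alkenes alone.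

**Step 6**
Reactants: 7 dienol
Product: 9 diethyl [(2E,4E)-5-[(1R,4R)-4-(TBS-oxy)-2,6,6-trimethylcyclohex-2-en-1-yl]-3-methylpenta-2,4-dien-1-yl]phosphonate, via dienyl bromide 8 (not isolated)
Conditions: CBr4, PPh3, CH2Cl2, −20 °C; solvent exchange; P(OEt)3, toluene, 90 °C
Reagents that add atoms: triethyl phosphite, CCOP(OCC)OCC
Why: Appel bromination (SN2 at the primary allylic carbon, no acid) followed by a Michaelis–Arbuzov reaction should give the C15 allylic phosphonate with the 2E geometry unchanged.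

**Step 7**
Reactants: 9 C15 phosphonate; 10 (2E,4E,6E)-2,7-dimethylocta-2,4,6-trienedial (3 equiv)
Product: 11 C25 aldehyde (all-E ring B hexaenal ending in the C12 formyl group)
Conditions: KOt-Bu, THF, −30 °C; anion added to 10, −30 °C to 0 °C
Reagents that add atoms: none
Why: Horner–Wadsworth–Emmons olefination of the allylic phosphonate anion with one formyl group of the symmetric dialdehyde in excess should form C11'=C12' as the E alkene and keep the second formyl group for step 10.

**Step 8**
Reactants: 12 methyl 2-(hydroxymethyl)acrylate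
Product: 13 methyl 2-[(TBS-oxy)methyl]acrylate
Conditions: TBSCl, imidazole, CH2Cl2, 0 °C to rt
Reagents that add atoms: tert-butyldimethylsilyl chloride, CC(C)(C)[Si](C)(C)Cl
Why: Standard silylation of the primary allylic alcohol installs the C19 protecting group that stays until the last step.

**Step 9**
Reactants: 13 silylated acrylate (3 equiv); 14 diethyl allylphosphonate
Product: 15 methyl (2E)-2-[(TBS-oxy)methyl]-4-(diethoxyphosphoryl)but-2-enoate
Conditions: second-generation Hoveyda–Grubbs catalyst (C31H38Cl2N2ORu, 5 mol %), CH2Cl2, 40 °C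
Reagents that add atoms: none
Why: Cross-metathesis of a 1,1-disubstituted acrylate with a terminal alkene is known to give the trisubstituted enoate with the new substituent trans to the ester, which sets C9=C10 with C11 cis to CH2OTBS.

**Step 10**
Reactants: 11 C25 aldehyde; 15 C5 phosphonate
Product: 16 C30 methyl ester (all-E ring B octaenoate with CH2OTBS on C9 and the ester as C8)
Conditions: LiN(SiMe3)2, THF, −78 °C; then 11, −78 °C to −20 °C
Reagents that add atoms: none
Why: Vinylogous Horner–Wadsworth–Emmons reaction of the γ-phosphono enoate, the reaction type used with crotonate-derived C5 phosphonates in polyene synthesis, should join C11 to C12 as the E alkene, and the low temperature is meant to suppress loss of silanolate from the dienolate and rotation about C9–C10.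

**Step 11**
Reactants: 16 C30 ester
Product: 17 C30 allylic alcohol (C8 as CH2OH)
Conditions: i-Bu2AlH, CH2Cl2, −78 °C; Rochelle salt work-up
Reagents that add atoms: none
Why: 1,2-Reduction of the polyenoate with i-Bu2AlH is the standard route from apo-carotenoates to apo-carotenols and should leave the three silyl-protected oxygens in place.

**Step 12**
Reactants: 17 C30 alcohol
Product: 18 C30 aldehyde (C8 formyl group)
Conditions: MnO2 (activated, excess), CH2Cl2, rt
Reagents that add atoms: none
Why: MnO2 oxidises primary polyenylic alcohols selectively to the aldehydes under neutral conditions, and all other hydroxyl groups are silylated.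

**Step 13**
Reactants: 19 (4R,6R)-4-hydroxy-2,2,6-trimethylcyclohexanone
Product: 20 (4R,6R)-4-(TBS-oxy)-2,2,6-trimethylcyclohexanone
Conditions: TBSCl, imidazole, DMF, rt
Reagents that add atoms: tert-butyldimethylsilyl chloride, CC(C)(C)[Si](C)(C)Cl
Why: Standard silylation protects the C3 hydroxyl group, whose configuration is the C3 stereocentre of the target.

**Step 14**
Reactants: 20 silylated ketone
Product: 21 (4R)-4-(TBS-oxy)-2,6,6-trimethylcyclohex-1-en-1-yl trifluoromethanesulfonate
Conditions: LiN(i-Pr)2, THF, −78 °C to 0 °C; PhNTf2, 0 °C to rt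
Reagents that add atoms: N-phenylbis(trifluoromethanesulfonimide), O=S(=O)(N(c1ccccc1)S(=O)(=O)C(F)(F)F)C(F)(F)F
Why: The ketone has a single α-hydrogen, so only one enolate can form and it is trapped as the tetrasubstituted enol triflate (the future C5=C6 bond), which deliberately erases the methyl-bearing stereocentre.

**Step 15**
Reactants: 21 enol triflate
Product: 22 methyl (4R)-4-(TBS-oxy)-2,6,6-trimethylcyclohex-1-ene-1-carboxylate
Conditions: Pd(OAc)2 (5 mol %), PPh3, CO (1 atm), MeOH, Et3N, DMF, 60 °C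
Reagents that add atoms: carbon monoxide, [C-]#[O+]; methanol, CO
Why: Palladium-catalysed alkoxycarbonylation of an enol triflate (oxidative addition of zerovalent palladium, CO insertion, methanolysis) introduces C7 at the hindered ring carbon C6.

**Step 16**
Reactants: 22 ring ester
Product: 23 [(4R)-4-(TBS-oxy)-2,6,6-trimethylcyclohex-1-en-1-yl]methanol
Conditions: i-Bu2AlH, CH2Cl2, −78 °C to 0 °C; Rochelle salt work-up
Reagents that add atoms: none
Why: Hydride reduction of the conjugated ester with i-Bu2AlH gives the primary allylic alcohol without touching the tetrasubstituted alkene.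

**Step 17**
Reactants: 23 allylic alcohol
Product: 25 (4R)-1-(chloromethyl)-4-(TBS-oxy)-2,6,6-trimethylcyclohex-1-ene, via allylic mesylate 24 (not isolated)
Conditions: MsCl, 2,4,6-collidine, LiCl, DMF, 0 °C
Reagents that add atoms: lithium chloride, [Li+].[Cl-]
Why: Mesylation and in situ SN2 displacement by chloride at the primary allylic carbon should proceed without allylic transposition, since attack at C5 would give a tertiary chloride.

**Step 18**
Reactants: 25 ring A allyl chloride (slight excess over barium, excess over 18); 18 C30 aldehyde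
Product: 27 tris-TBS C40 carbinol (C8 alcohol as both epimers), via allylbarium chloride 26 (not isolated)
Conditions: BaI2, LiC12H10 (lithium biphenylide, 2 equiv per BaI2), THF, rt; then 25, −78 °C; then 18, −78 °C; aq NH4Cl at −78 °C
Reagents that add atoms: none
Why: Activated barium inserts into the C7–Cl bond of 25 to give the primary σ-allylbarium 26, which at −78 °C does not equilibrate with its tertiary allyl isomer and adds 1,2 to the formyl group of 18 through the metal-bearing carbon C7, so the C7–C8 bond forms and the C5=C6 double bond of ring A stays in place. The closest known reaction type is the α-selective 1,2-addition of γ,γ-disubstituted allylbarium reagents (prenyl- and geranylbarium) to aldehydes, enals included. No ring is closed. The only new stereocentre, C8, is not controlled and need not be, because both epimers give the same ketone in step 19. The step needs α- over γ-attack, which the fully substituted C5 (γ-attack would build a quaternary carbon there) and the long ionic C–Ba bond should secure, and 1,2- over conjugate addition along the polyene, which the hard barium reagent and the aldehyde carbonyl should secure. Chloride 25 is kept in slight excess over barium so that no reducing metal is left to transfer electrons to the polyenal, and the cold quench is meant to prevent migration of the C19 silyl group to the new C8 alkoxide.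

**Step 19**
Reactants: 27 C40 carbinol
Product: 28 tris-TBS siphonaxanthin (C8 ketone)
Conditions: Dess–Martin periodinane, NaHCO3, CH2Cl2, 0 °C
Reagents that add atoms: none
Why: Dess–Martin oxidation of the secondary polyenylic alcohol under buffered conditions converges both C8 epimers on the ketone and should not move the C5=C6 double bond into conjugation.

**Step 20**
Reactants: 28 tris-TBS ketone
Product: 29 siphonaxanthin, (3R,3'R,6'R)-3,3',19-trihydroxy-7,8-dihydro-β,ε-caroten-8-one
Conditions: HF·pyridine, pyridine, THF, 0 °C to rt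
Reagents that add atoms: none
Why: Fluoride cleavage of the three silyl ethers with pyridine-buffered HF is chosen because basic fluoride could enolise the β,γ-unsaturated ketone at C7 and strong acid could ionise the allylic C3' alcohol; no stereocentre is touched.

**Compound list**
1 | (R)-α-ionone, (3E)-4-[(1R)-2,6,6-trimethylcyclohex-2-en-1-yl]but-3-en-2-one | CC1=CCCC(C)(C)[C@H]1/C=C/C(C)=O | starting material
2 | triethyl phosphonoacetate | CCOC(=O)CP(=O)(OCC)OCC | starting material
3 | ethyl (2E,4E)-3-methyl-5-[(1R)-2,6,6-trimethylcyclohex-2-en-1-yl]penta-2,4-dienoate | CC1=CCCC(C)(C)[C@H]1/C=C/C(C)=C/C(=O)OCC | intermediate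
4 | ethyl (2E,4E)-3-methyl-5-[(1R)-2,6,6-trimethyl-4-oxocyclohex-2-en-1-yl]penta-2,4-dienoate | CC1=CC(=O)CC(C)(C)[C@H]1/C=C/C(C)=C/C(=O)OCC | intermediate
5 | ethyl (2E,4E)-5-[(1R,4R)-4-hydroxy-2,6,6-trimethylcyclohex-2-en-1-yl]-3-methylpenta-2,4-dienoate | CC1=C[C@H](O)CC(C)(C)[C@H]1/C=C/C(C)=C/C(=O)OCC | intermediate
6 | ethyl (2E,4E)-5-[(1R,4R)-4-(tert-butyldimethylsilyloxy)-2,6,6-trimethylcyclohex-2-en-1-yl]-3-methylpenta-2,4-dienoate | CC1=C[C@H](O[Si](C)(C)C(C)(C)C)CC(C)(C)[C@H]1/C=C/C(C)=C/C(=O)OCC | intermediate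
7 | (2E,4E)-5-[(1R,4R)-4-(tert-butyldimethylsilyloxy)-2,6,6-trimethylcyclohex-2-en-1-yl]-3-methylpenta-2,4-dien-1-ol | CC1=C[C@H](O[Si](C)(C)C(C)(C)C)CC(C)(C)[C@H]1/C=C/C(C)=C/CO | intermediate
8 | 1-bromide corresponding to alcohol 7 (2E,4E dienyl bromide) | CC1=C[C@H](O[Si](C)(C)C(C)(C)C)CC(C)(C)[C@H]1/C=C/C(C)=C/CBr | intermediate (formed in step 6, not isolated)
9 | diethyl [(2E,4E)-5-[(1R,4R)-4-(tert-butyldimethylsilyloxy)-2,6,6-trimethylcyclohex-2-en-1-yl]-3-methylpenta-2,4-dien-1-yl]phosphonate | CC1=C[C@H](O[Si](C)(C)C(C)(C)C)CC(C)(C)[C@H]1/C=C/C(C)=C/CP(=O)(OCC)OCC | intermediate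
10 | (2E,4E,6E)-2,7-dimethylocta-2,4,6-trienedial | O=C/C(C)=C/C=C/C=C(C)/C=O | starting material
11 | (2E,4E,6E,8E,10E,12E)-13-[(1R,4R)-4-(tert-butyldimethylsilyloxy)-2,6,6-trimethylcyclohex-2-en-1-yl]-2,7,11-trimethyltrideca-2,4,6,8,10,12-hexaenal (C25 aldehyde, formyl carbon = C12) | CC1=C[C@H](O[Si](C)(C)C(C)(C)C)CC(C)(C)[C@H]1/C=C/C(C)=C/C=C/C(C)=C/C=C/C=C(C)/C=O | intermediate
12 | methyl 2-(hydroxymethyl)acrylate | C=C(CO)C(=O)OC | starting material
13 | methyl 2-[(tert-butyldimethylsilyloxy)methyl]acrylate | C=C(CO[Si](C)(C)C(C)(C)C)C(=O)OC | intermediate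
14 | diethyl allylphosphonate | C=CCP(=O)(OCC)OCC | starting material
15 | methyl (2E)-2-[(tert-butyldimethylsilyloxy)methyl]-4-(diethoxyphosphoryl)but-2-enoate (phosphonomethyl group cis to CH2OTBS) | CCOP(=O)(OCC)C/C=C(\CO[Si](C)(C)C(C)(C)C)C(=O)OC | intermediate
16 | methyl (2E,4E,6E,8E,10E,12E,14E,16E)-2-[(tert-butyldimethylsilyloxy)methyl]-17-[(1R,4R)-4-(tert-butyldimethylsilyloxy)-2,6,6-trimethylcyclohex-2-en-1-yl]-6,11,15-trimethylheptadeca-2,4,6,8,10,12,14,16-octaenoate (C30 ester, ester carbon = C8) | CC1=C[C@H](O[Si](C)(C)C(C)(C)C)CC(C)(C)[C@H]1/C=C/C(C)=C/C=C/C(C)=C/C=C/C=C(C)/C=C/C=C(\CO[Si](C)(C)C(C)(C)C)C(=O)OC | intermediate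
17 | C30 allylic alcohol: the 1-ol corresponding to ester 16 (C8 as CH2OH, C11 cis to CH2OTBS, all other chain alkenes E) | CC1=C[C@H](O[Si](C)(C)C(C)(C)C)CC(C)(C)[C@H]1/C=C/C(C)=C/C=C/C(C)=C/C=C/C=C(C)/C=C/C=C(\CO[Si](C)(C)C(C)(C)C)CO | intermediate
18 | C30 aldehyde: the 1-al corresponding to ester 16 (C8 formyl group trans to C11, all-E) | CC1=C[C@H](O[Si](C)(C)C(C)(C)C)CC(C)(C)[C@H]1/C=C/C(C)=C/C=C/C(C)=C/C=C/C=C(C)/C=C/C=C(\CO[Si](C)(C)C(C)(C)C)C=O | intermediate
19 | (4R,6R)-4-hydroxy-2,2,6-trimethylcyclohexan-1-one (actinol) | O=C1[C@H](C)C[C@@H](O)CC1(C)C | starting material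
20 | (4R,6R)-4-(tert-butyldimethylsilyloxy)-2,2,6-trimethylcyclohexan-1-one | O=C1[C@H](C)C[C@@H](O[Si](C)(C)C(C)(C)C)CC1(C)C | intermediate
21 | (4R)-4-(tert-butyldimethylsilyloxy)-2,6,6-trimethylcyclohex-1-en-1-yl trifluoromethanesulfonate | FC(F)(F)S(=O)(=O)OC1=C(C)C[C@@H](O[Si](C)(C)C(C)(C)C)CC1(C)C | intermediate
22 | methyl (4R)-4-(tert-butyldimethylsilyloxy)-2,6,6-trimethylcyclohex-1-ene-1-carboxylate | COC(=O)C1=C(C)C[C@@H](O[Si](C)(C)C(C)(C)C)CC1(C)C | intermediate
23 | [(4R)-4-(tert-butyldimethylsilyloxy)-2,6,6-trimethylcyclohex-1-en-1-yl]methanol | OCC1=C(C)C[C@@H](O[Si](C)(C)C(C)(C)C)CC1(C)C | intermediate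
24 | methanesulfonate of alcohol 23 | CS(=O)(=O)OCC1=C(C)C[C@@H](O[Si](C)(C)C(C)(C)C)CC1(C)C | intermediate (formed in step 17, not isolated)
25 | (4R)-4-(tert-butyldimethylsilyloxy)-1-(chloromethyl)-2,6,6-trimethylcyclohex-1-ene | ClCC1=C(C)C[C@@H](O[Si](C)(C)C(C)(C)C)CC1(C)C | intermediate
26 | {[(4R)-4-(tert-butyldimethylsilyloxy)-2,6,6-trimethylcyclohex-1-en-1-yl]methyl}barium chloride | Cl[Ba]CC1=C(C)C[C@@H](O[Si](C)(C)C(C)(C)C)CC1(C)C | intermediate (formed in step 18, not isolated)
27 | (3R,3'R,6'R)-3,3',19-tris(tert-butyldimethylsilyloxy)-7,8-dihydro-β,ε-caroten-8-ol (both C8 epimers, chain all-E) | CC1=C[C@H](O[Si](C)(C)C(C)(C)C)CC(C)(C)[C@H]1/C=C/C(C)=C/C=C/C(C)=C/C=C/C=C(C)/C=C/C=C(\CO[Si](C)(C)C(C)(C)C)C(O)CC1=C(C)C[C@@H](O[Si](C)(C)C(C)(C)C)CC1(C)C | intermediate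
28 | (3R,3'R,6'R)-3,3',19-tris(tert-butyldimethylsilyloxy)-7,8-dihydro-β,ε-caroten-8-one | CC1=C[C@H](O[Si](C)(C)C(C)(C)C)CC(C)(C)[C@H]1/C=C/C(C)=C/C=C/C(C)=C/C=C/C=C(C)/C=C/C=C(\CO[Si](C)(C)C(C)(C)C)C(=O)CC1=C(C)C[C@@H](O[Si](C)(C)C(C)(C)C)CC1(C)C | intermediate
29 | siphonaxanthin, (3R,3'R,6'R)-3,3',19-trihydroxy-7,8-dihydro-β,ε-caroten-8-one | CC1=C[C@H](O)CC(C)(C)[C@H]1/C=C/C(C)=C/C=C/C(C)=C/C=C/C=C(C)/C=C/C=C(\CO)C(=O)CC1=C(C)C[C@@H](O)CC1(C)C | target

**Totals**
Total steps: 20. Longest linear sequence: 13 steps (steps 1–7, 10–12, 18–20).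

**Steps most likely to fail**

Step 18. The allylbarium may attack through its γ-terminus C5 (allylic transposition), residual barium may transfer electrons to the polyenal, or the C19 silyl group may migrate to the C8 alkoxide. The fallback sets out from 25 and comes back at 28. Chloride 25 is treated with PhSO2Na (DMF, rt) to give the allyl phenyl sulfone F1. Its lithio derivative (n-BuLi, THF, −78 °C) adds 1,2 to aldehyde 18 to give the β-hydroxy sulfone F2. Dess–Martin oxidation gives the β-keto sulfone F3, and reductive desulfonylation with SmI2 (THF/MeOH, −78 °C) gives 28.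

Step 10. The phosphonate dienolate may lose silanolate by β-elimination, or rotate about C9–C10 and erode the alkene geometry. The fallback sets out from 11 and comes back at 17; it takes the C9=C10 geometry from a ring.
- Aldehyde 11 is reduced (NaBH4, MeOH/THF, 0 °C) to the C25 allylic alcohol F4 and converted with PPh3·HBr (CH2Cl2, 0 °C) into the C25 triphenylphosphonium bromide F5.
- Separately, 1,3-dihydroxyacetone and ethyl (triphenylphosphoranylidene)acetate (CH2Cl2, rt) give, after spontaneous lactonisation, 4-(hydroxymethyl)furan-2(5H)-one F6.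
- F6 is silylated (Et3SiCl, imidazole) to the triethylsilyl ether F7 and reduced (i-Bu2AlH, CH2Cl2, −78 °C) to the lactol F8.
- Wittig reaction of the ylide of F5 (NaN(SiMe3)2, THF, −78 °C to 0 °C) with F8 opens the lactol to the C30 mono-triethylsilyl diol F9, in which the former ring holds C11 cis to the free CH2OH.
- TBS protection gives the bis-silyl ether F10, and selective removal of the primary triethylsilyl group (pyridinium p-toluenesulfonate, MeOH/CH2Cl2, 0 °C) gives 17.

Step 3. Hydride delivery may show poor facial selectivity and give the cis alcohol. The fallback sets out from 4 and comes back at 5. Reduction of 4 with NaBH4/CeCl3 (MeOH, −78 °C) and separation gives the cis alcohol F11. Mitsunobu reaction with 4-nitrobenzoic acid (PPh3, diisopropyl azodicarboxylate, THF, 0 °C) gives the inverted 4-nitrobenzoate F12, and ethanolysis (K2CO3, EtOH) gives 5.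

**Further compounds**
F1 | step 18 | {[(4R)-4-(tert-butyldimethylsilyloxy)-2,6,6-trimethylcyclohex-1-en-1-yl]methyl} phenyl sulfone | O=S(=O)(CC1=C(C)C[C@@H](O[Si](C)(C)C(C)(C)C)CC1(C)C)c1ccccc1
F2 | step 18 | 7-(phenylsulfonyl) derivative of carbinol 27 (β-hydroxy sulfone, diastereomer mixture at C7 and C8) | CC1=C[C@H](O[Si](C)(C)C(C)(C)C)CC(C)(C)[C@H]1/C=C/C(C)=C/C=C/C(C)=C/C=C/C=C(C)/C=C/C=C(\CO[Si](C)(C)C(C)(C)C)C(O)C(C1=C(C)C[C@@H](O[Si](C)(C)C(C)(C)C)CC1(C)C)S(=O)(=O)c1ccccc1
F3 | step 18 | 7-(phenylsulfonyl) derivative of ketone 28 (β-keto sulfone) | CC1=C[C@H](O[Si](C)(C)C(C)(C)C)CC(C)(C)[C@H]1/C=C/C(C)=C/C=C/C(C)=C/C=C/C=C(C)/C=C/C=C(\CO[Si](C)(C)C(C)(C)C)C(=O)C(C1=C(C)C[C@@H](O[Si](C)(C)C(C)(C)C)CC1(C)C)S(=O)(=O)c1ccccc1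
F4 | step 10 | C25 allylic alcohol, the 1-ol corresponding to aldehyde 11 | CC1=C[C@H](O[Si](C)(C)C(C)(C)C)CC(C)(C)[C@H]1/C=C/C(C)=C/C=C/C(C)=C/C=C/C=C(C)/CO
F5 | step 10 | C25 triphenylphosphonium bromide derived from F4 | CC1=C[C@H](O[Si](C)(C)C(C)(C)C)CC(C)(C)[C@H]1/C=C/C(C)=C/C=C/C(C)=C/C=C/C=C(C)/C[P+](c1ccccc1)(c1ccccc1)c1ccccc1.[Br-]
F6 | step 10 | 4-(hydroxymethyl)furan-2(5H)-one | O=C1OCC(CO)=C1
F7 | step 10 | 4-[(triethylsilyloxy)methyl]furan-2(5H)-one | O=C1OCC(CO[Si](CC)(CC)CC)=C1
F8 | step 10 | 4-[(triethylsilyloxy)methyl]-2,5-dihydrofuran-2-ol | OC1OCC(CO[Si](CC)(CC)CC)=C1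
F9 | step 10 | C30 diol mono-triethylsilyl ether (C19 hydroxyl free and cis to C11, C8 as CH2OSiEt3) | CC1=C[C@H](O[Si](C)(C)C(C)(C)C)CC(C)(C)[C@H]1/C=C/C(C)=C/C=C/C(C)=C/C=C/C=C(C)/C=C/C=C(\CO)CO[Si](CC)(CC)CC
F10 | step 10 | C30 bis-silyl ether (C19 as CH2OTBS, C8 as CH2OSiEt3) | CC1=C[C@H](O[Si](C)(C)C(C)(C)C)CC(C)(C)[C@H]1/C=C/C(C)=C/C=C/C(C)=C/C=C/C=C(C)/C=C/C=C(\CO[Si](C)(C)C(C)(C)C)CO[Si](CC)(CC)CC
F11 | step 3 | ethyl (2E,4E)-5-[(1R,4S)-4-hydroxy-2,6,6-trimethylcyclohex-2-en-1-yl]-3-methylpenta-2,4-dienoate (cis alcohol) | CC1=C[C@@H](O)CC(C)(C)[C@H]1/C=C/C(C)=C/C(=O)OCC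
F12 | step 3 | 4-nitrobenzoate of alcohol 5 (1R,4R) | CC1=C[C@H](OC(=O)c2ccc(cc2)[N+](=O)[O-])CC(C)(C)[C@H]1/C=C/C(C)=C/C(=O)OCC
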